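## Retrosynthetic overview

1. The target comes from a tricyclic 7,8-diol bearing C1–OTBS and a 3-methylidene group. The operations are two angelate esters, oxidation of the C1 alcohol to the ketone, and migration of the alkene into conjugation.
2. The key disconnection is C5–C6, so ring C (the cycloheptane) closes last. Cp2TiCl opens a C6–C7 epoxide to the tertiary C6 radical. This radical adds 7-exo to the C=N carbon of a cyclobutanone tosylhydrazone, and loss of sulfinate and N2 leaves C5–H.
3. Ring A (cyclobutane) and ring B (six-membered ring) form together, before ring C. The reaction is an intramolecular vinylketene–alkene [2+2] of an acyclic C15 trienoic acid, and the C1 silyl ether steers the face.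
4. The C15 chain comes from prenal and two units of methyl 3-methylbut-2-enoate. Two catalytic asymmetric vinylogous Mukaiyama aldol additions set C8 and C1. C7 follows from C8 by hydroxyl-directed epoxidation.

**Numbering used for all compounds (longipinane numbering of the target):**
- C1 is the ketone carbon, and C2=C3 is the enone alkene (C3 bears a methyl).
- C4 and C11 are the cyclobutane CH carbons bonded to C3 and C1.
- C5 is the cyclobutane CH bonded to C6, and C6 is CMe2.
- C7 (next to C6) and C8 are the acyloxy carbons, and C9 is CH2.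
- C10 is the quaternary cyclobutane carbon.
- The target is (4R,5S,7S,8S,10R,11R), and the 7,8-diester is trans.

**Assumption:** both aldol steps use the same enantiomer of the bisphosphoramide catalyst, the one that gives the (S)-carbinol.

## Route

Step 1
Reactants: 1 methyl 3-methylbut-2-enoate
Product: 2 tert-butyl[(1-methoxy-3-methylbuta-1,3-dien-1-yl)oxy]dimethylsilane
Conditions: LiN(i-Pr)2, THF, −78 °C; TBSCl, DMPU, −78 °C → rt
Reagents that add atoms: tert-butyldimethylsilyl chloride, CC(C)(C)[Si](C)(C)Cl
Why: Kinetic γ-deprotonation of the senecioate and O-silylation of the extended lithium dienolate (silyl ketene acetal formation) is standard, and no stereocentre is formed.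

Step 2
Reactants: 2 silyl dienol ether; 3 3-methylbut-2-enal (prenal)
Product: 4 methyl (2E,5S)-5-hydroxy-3,7-dimethylocta-2,6-dienoate
Conditions: SiCl4 (1.1 equiv), binaphthyldiamine-derived bisphosphoramide (5 mol %), i-Pr2NEt (10 mol %), CH2Cl2, −78 °C; aq NaHCO3
Reagents that add atoms: none
Why: In this catalytic enantioselective vinylogous Mukaiyama aldol addition (Lewis-base-activated SiCl4) the senecioate dienolate reacts only at its γ-carbon with conjugated aldehydes to give the (E)-enoate, and the chiral phosphoramide-bound silicon cation blocks one aldehyde face, which sets C8 as (S).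

Step 3
Reactants: 4 hydroxy ester
Product: 5 methyl (2E,5S)-3,7-dimethyl-5-(triethylsilyloxy)octa-2,6-dienoate
Conditions: TESCl, imidazole, CH2Cl2, 0 °C
Reagents that add atoms: chlorotriethylsilane, CC[Si](CC)(CC)Cl
Why: This is routine silyl ether formation, and TES is chosen because it can later be removed in the presence of TBS.

Step 4
Reactants: 5 TES ester
Product: 6 (2E,5S)-3,7-dimethyl-5-(triethylsilyloxy)octa-2,6-dien-1-ol
Conditions: i-Bu2AlH (2.3 equiv), CH2Cl2, −78 °C; aq potassium sodium tartrate
Reagents that add atoms: none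
Why: i-Bu2AlH reduces the conjugated ester 1,2 to the allylic alcohol without touching the silyl ether, the alkene geometry or C8.

Step 5
Reactants: 6 allylic alcohol
Product: 7 (2E,5S)-3,7-dimethyl-5-(triethylsilyloxy)octa-2,6-dienal
Conditions: MnO2 (15 equiv), CH2Cl2, rt
Reagents that add atoms: none
Why: MnO2 oxidises only the primary allylic alcohol and keeps the (E)-geometry.

Step 6
Reactants: 7 enal; 2 silyl dienol ether
Product: 8 methyl (2E,5S,6E,9S)-5-hydroxy-3,7,11-trimethyl-9-(triethylsilyloxy)dodeca-2,6,10-trienoate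
Conditions: SiCl4 (1.1 equiv), same bisphosphoramide (5 mol %), i-Pr2NEt (10 mol %), CH2Cl2, −78 °C; aq NaHCO3
Reagents that add atoms: none
Why: A second vinylogous Mukaiyama aldol addition under pure catalyst control (C8 is five atoms away) sets C1 as (S) and completes the C15 chain with both trisubstituted alkenes (E).

Step 7
Reactants: 8 hydroxy ester
Product: 9 methyl (2E,5S,6E,9S)-5-(tert-butyldimethylsilyloxy)-3,7,11-trimethyl-9-(triethylsilyloxy)dodeca-2,6,10-trienoate
Conditions: TBSCl, imidazole, DMF, rt
Reagents that add atoms: tert-butyldimethylsilyl chloride, CC(C)(C)[Si](C)(C)Cl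
Why: Routine silylation gives the robust, bulky C1 ether, which protects the alcohol from the ketene and later acts as the stereocontrol element.

Step 8
Reactants: 9 bis-silyl ester
Product: 10 potassium (2E,5S,6E,9S)-5-(tert-butyldimethylsilyloxy)-3,7,11-trimethyl-9-(triethylsilyloxy)dodeca-2,6,10-trienoate
Conditions: KOSiMe3 (1.2 equiv), THF, rt
Reagents that add atoms: potassium trimethylsilanolate, C[Si](C)(C)[O-].[K+]
Why: Anhydrous silanolate cleavage of the methyl ester gives the potassium carboxylate without acid or water, so both silyl ethers and both alkene geometries survive.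

Step 9
Reactants: 10 potassium carboxylate
Product: 14 bicyclic hydroxy ketone (bicyclo[3.1.1]heptan-6-one with free C8–OH; 1S 4R 8S 10R 11R), via acid chloride 11 (not isolated), via vinylketene 12 (not isolated), via bicyclic TES ether 13 (not isolated)
Conditions: (COCl)2 (1.1 equiv), PhMe, 0 °C → rt; added over 6 h to Et3N (5 equiv), PhMe (3 mM), 110 °C; filter, concentrate; PPTS (0.1 equiv), MeOH–CH2Cl2, 0 °C
Reagents that add atoms: none
Why: This intramolecular vinylketene–alkene [2+2] cycloaddition is the reaction that converts geranoyl and farnesoyl chlorides into 2-methylidenebicyclo[3.1.1]heptan-6-ones: 1,4-dehydrochlorination at the methyl cis to COCl gives 12; its carbonyl carbon bonds to C11 and its α-carbon to the cation-stabilising C10 (bridged mode); the (E)-alkene places the C10 methyl syn to the new three-carbon bridge and the side chain over the carbonyl bridge; allylic 1,3-strain between the C1 substituents and the C10 methyl makes the ketene add anti to OTBS, so C4, C10 and C11 follow from C1; PPTS/MeOH then removes only TES.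

Step 10
Reactants: 14 bicyclic hydroxy ketone
Product: 15 epoxy alcohol (7R,8S; otherwise as 14)
Conditions: VO(acac)2 (3 mol %), t-BuOOH (1.3 equiv, decane), CH2Cl2, 0 °C
Reagents that add atoms: tert-butyl hydroperoxide, CC(C)(C)OO
Why: Hydroxyl-directed epoxidation touches only the allylic C6=C7 alkene, not the remote methylidene, and avoids peracid that would Baeyer–Villiger the cyclobutanone; delivery syn to OH in the conformer that avoids allylic 1,3-strain with the cis methyl gives the threo epoxy alcohol (about 6:1), which sets C7.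

Step 11
Reactants: 15 epoxy alcohol
Product: 16 cyclobutanone tosylhydrazone of 15
Conditions: TsNHNH2 (1.1 equiv), MeOH, rt → 40 °C
Reagents that add atoms: p-toluenesulfonyl hydrazide, Cc1ccc(cc1)S(=O)(=O)NN
Why: In this hydrazone condensation the strained cyclobutanone is the only carbonyl and condenses readily (ketones of this type undergo Wolff–Kishner reduction), and the neutral conditions spare the epoxide.

Step 12 (key step)
Reactants: 16 epoxy tosylhydrazone
Product: 19 tricyclic diol (1S,4R,5S,7S,8S,10R,11R)-1-(tert-butyldimethylsilyloxy)-3-methylidenelongipinane-7,8-diol, via tricyclic tosylhydrazide 17 (not isolated), via bridgehead diazene 18 (not isolated)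
Conditions: Cp2TiCl2 (3 equiv), Mn dust (8 equiv), THF (5 mM, slow addition of 16), rt; then MeOH, K2CO3 (3 equiv), 65 °C
Reagents that add atoms: none
Why: Proposed new method: Cp2TiCl (trivalent titanium, made in the flask) cleaves the C6–O bond of the trisubstituted epoxide homolytically to give the tertiary C6 radical while C7–O keeps its configuration; the C10 side chain lies on the cyclobutane face opposite the three-carbon bridge, directly under the C5=N carbon (about 2.1 Å across the ring from C10), so a 7-exo addition, helped by release of the sp2 angle strain of the four-membered ring, can form C5–C6 only from that face and thereby fixes C5; a second Cp2TiCl reduces the stabilised hydrazinyl radical, methanolysis gives 17, base expels sulfinate, and the bridgehead diazene 18 loses N2 with H left where N stood; the closest known reactions are titanocene-mediated epoxide radical cyclisations onto C=O, C≡N and activated C=C acceptors (seven-membered rings included), iron-hydride alkene–sulfonylhydrazone couplings followed by reductive C–N cleavage, and radical cyclisations onto N-aziridinylimines.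

Step 13
Reactants: 19 tricyclic diol; 20 angelic acid ((Z)-2-methylbut-2-enoic acid)
Product: 22 7,8-bis-angelate 1-TBS ether, via mixed anhydride 21 (not isolated)
Conditions: 20 (6 equiv), 2,4,6-trichlorobenzoyl chloride (6 equiv), Et3N (6 equiv), PhMe, rt, 2 h; then 19, 85 °C, 48 h
Reagents that add atoms: none
Why: Yamaguchi-type mixed-anhydride acylation without a nucleophilic catalyst is the established non-isomerising way to make angelates, so both (Z)-alkenes are kept and no stereocentre is touched.

Step 14
Reactants: 22 bis-angelate TBS ether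
Product: 23 (1S)-1-hydroxy-3-methylidenelongipinane-7,8-diyl bis-angelate
Conditions: HF·pyridine, pyridine, THF, 0 °C → rt
Reagents that add atoms: none
Why: Buffered fluoride desilylation removes the TBS group without hydrolysing or isomerising the angelates and without protonating the pinene-type methylidene.

Step 15
Reactants: 23 homoallylic alcohol
Product: 25 (4R,5S,7S,8S,10R,11R)-7,8-diangeloyloxylongipin-2-en-1-one (target), via unconjugated ketone 24 (not isolated)
Conditions: IBX (3 equiv), EtOAc, 75 °C; filter; DBU (0.1 equiv), rt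
Reagents that add atoms: none
Why: IBX oxidation removes the now-superfluous C1 stereocentre, and catalytic base moves the β,γ-methylidene into conjugation (thermodynamic verbenone-type enone) under conditions too mild to turn angelate into tiglate; C11 cannot epimerise because it is a bridgehead.

## Compound list

1 | methyl 3-methylbut-2-enoate | COC(=O)C=C(C)C | starting material
2 | tert-butyl[(1-methoxy-3-methylbuta-1,3-dien-1-yl)oxy]dimethylsilane (ketene acetal geometry inconsequential) | C=C(C)C=C(OC)O[Si](C)(C)C(C)(C)C | intermediate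
3 | 3-methylbut-2-enal (prenal) | CC(C)=CC=O | starting material
4 | methyl (2E,5S)-5-hydroxy-3,7-dimethylocta-2,6-dienoate | COC(=O)/C=C(\C)C[C@H](O)C=C(C)C | intermediate
5 | methyl (2E,5S)-3,7-dimethyl-5-(triethylsilyloxy)octa-2,6-dienoate | COC(=O)/C=C(\C)C[C@H](O[Si](CC)(CC)CC)C=C(C)C | intermediate
6 | (2E,5S)-3,7-dimethyl-5-(triethylsilyloxy)octa-2,6-dien-1-ol | OC/C=C(\C)C[C@H](O[Si](CC)(CC)CC)C=C(C)C | intermediate
7 | (2E,5S)-3,7-dimethyl-5-(triethylsilyloxy)octa-2,6-dienal | O=C/C=C(\C)C[C@H](O[Si](CC)(CC)CC)C=C(C)C | intermediate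
8 | methyl (2E,5S,6E,9S)-5-hydroxy-3,7,11-trimethyl-9-(triethylsilyloxy)dodeca-2,6,10-trienoate | COC(=O)/C=C(\C)C[C@H](O)/C=C(\C)C[C@H](O[Si](CC)(CC)CC)C=C(C)C | intermediate
9 | methyl (2E,5S,6E,9S)-5-(tert-butyldimethylsilyloxy)-3,7,11-trimethyl-9-(triethylsilyloxy)dodeca-2,6,10-trienoate | COC(=O)/C=C(\C)C[C@H](O[Si](C)(C)C(C)(C)C)/C=C(\C)C[C@H](O[Si](CC)(CC)CC)C=C(C)C | intermediate
10 | potassium salt of the acid of 9 | [K+].[O-]C(=O)/C=C(\C)C[C@H](O[Si](C)(C)C(C)(C)C)/C=C(\C)C[C@H](O[Si](CC)(CC)CC)C=C(C)C | intermediate
11 | acid chloride of 10 | ClC(=O)/C=C(\C)C[C@H](O[Si](C)(C)C(C)(C)C)/C=C(\C)C[C@H](O[Si](CC)(CC)CC)C=C(C)C | intermediate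
12 | vinylketene O=C5=C4H–C3(=CH2)–C2H2–C1H(OTBS)–C11H=C10(Me)–chain (1S, 8S, E-alkene) | O=C=CC(=C)C[C@H](O[Si](C)(C)C(C)(C)C)/C=C(\C)C[C@H](O[Si](CC)(CC)CC)C=C(C)C | intermediate
13 | 4-(tert-butyldimethylsilyloxy)-7-methyl-2-methylidene-7-[(2S)-4-methyl-2-(triethylsilyloxy)pent-3-en-1-yl]bicyclo[3.1.1]heptan-6-one; longipinane descriptors 1S,4R,8S,10R,11R; 7-methyl syn to the three-carbon bridge, side chain anti (over the carbonyl bridge), OTBS on the carbonyl-bridge side | CC(C)=C[C@@H](O[Si](CC)(CC)CC)C[C@@]2(C)[C@@H]3[C@@H](O[Si](C)(C)C(C)(C)C)CC(=C)[C@H]2C3=O | intermediate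
14 | as 13 with free (8S)-hydroxyl | CC(C)=C[C@@H](O)C[C@@]2(C)[C@@H]3[C@@H](O[Si](C)(C)C(C)(C)C)CC(=C)[C@H]2C3=O | intermediate
15 | as 14 with side chain (2S)-2-[(2R)-3,3-dimethyloxiran-2-yl]-2-hydroxyethyl (threo; 7R,8S) | CC1(C)O[C@@H]1[C@@H](O)C[C@@]2(C)[C@@H]3[C@@H](O[Si](C)(C)C(C)(C)C)CC(=C)[C@H]2C3=O | intermediate
16 | N-tosylhydrazone of 15 at the cyclobutanone (C5=N, geometry inconsequential) | CC1(C)O[C@@H]1[C@@H](O)C[C@@]2(C)[C@@H]3[C@@H](O[Si](C)(C)C(C)(C)C)CC(=C)[C@H]2C3=NNS(=O)(=O)c4ccc(C)cc4 | intermediate
17 | longipinane tosylhydrazide: C5 bears NH–NHTs (5R, N on the face of the three-carbon bridge), 7S,8S-diol, 1S-OTBS, 3-methylidene | O[C@H]1C[C@@]2(C)[C@@H]3[C@@H](O[Si](C)(C)C(C)(C)C)CC(=C)[C@H]2[C@]3(NNS(=O)(=O)c4ccc(C)cc4)C(C)(C)[C@@H]1O | intermediate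
18 | corresponding C5 diazene (C5–N=NH) | O[C@H]1C[C@@]2(C)[C@@H]3[C@@H](O[Si](C)(C)C(C)(C)C)CC(=C)[C@H]2[C@]3(N=N)C(C)(C)[C@@H]1O | intermediate
19 | (1S,4R,5S,7S,8S,10R,11R)-1-(tert-butyldimethylsilyloxy)-3-methylidenelongipinane-7,8-diol | O[C@H]1C[C@@]2(C)[C@@H]3[C@@H](O[Si](C)(C)C(C)(C)C)CC(=C)[C@H]2[C@@H]3C(C)(C)[C@@H]1O | intermediate
20 | angelic acid, (Z)-2-methylbut-2-enoic acid | C/C=C(/C)C(=O)O | starting material
21 | angelic 2,4,6-trichlorobenzoic anhydride | C/C=C(/C)C(=O)OC(=O)c1c(Cl)cc(Cl)cc1Cl | intermediate
22 | 7,8-bis-angelate of 19 | C/C=C(/C)C(=O)O[C@H]1C[C@@]2(C)[C@@H]3[C@@H](O[Si](C)(C)C(C)(C)C)CC(=C)[C@H]2[C@@H]3C(C)(C)[C@@H]1OC(=O)/C(C)=C\C | intermediate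
23 | (1S)-alcohol from 22 | C/C=C(/C)C(=O)O[C@H]1C[C@@]2(C)[C@@H]3[C@@H](O)CC(=C)[C@H]2[C@@H]3C(C)(C)[C@@H]1OC(=O)/C(C)=C\C | intermediate
24 | 7,8-diangeloyloxy-3-methylidenelongipinan-1-one | C/C=C(/C)C(=O)O[C@H]1C[C@@]2(C)[C@@H]3C(=O)CC(=C)[C@H]2[C@@H]3C(C)(C)[C@@H]1OC(=O)/C(C)=C\C | intermediate
25 | (4R,5S,7S,8S,10R,11R)-7,8-diangeloyloxylongipin-2-en-1-one | C/C=C(/C)C(=O)O[C@H]1C[C@@]2(C)[C@@H]3C(=O)C=C(C)[C@H]2[C@@H]3C(C)(C)[C@@H]1OC(=O)/C(C)=C\C | target

## Step count and risks

Total step count: 15. Longest linear sequence: 15 (1 → 2 → 4 → … → 25).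

**Step 12 (radical ring closure).**
- The risk is that the hindered tertiary radical disproportionates or is reduced before it adds to the fully substituted C=N carbon. The addition may also be reversible.
- The fallback sets out from 15. Condensation with 1-amino-2-phenylaziridine (freed from its acetate salt, EtOH, 0 °C) gives the N-(2-phenylaziridin-1-yl)imine F1.
- Treating F1 with Cp2TiCl2/Mn in THF containing 1,4-cyclohexadiene generates the same C6 radical.
- The aminyl radical formed on addition now collapses irreversibly, losing styrene and N2. This gives the C5 bridgehead radical, which takes H from the diene.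
- The acceptor thus becomes a fragmentation-driven one, and the separate sulfinate elimination is no longer needed. The fallback comes back to the route at 19.

**Step 9 (vinylketene [2+2]).**
- The risk is that the 1,4-dehydrochlorination needs 110 °C. There the ketene may dimerise or the allylic silyl ethers may suffer, so the yield could be low.
- The fallback sets out from 9. LiN(i-Pr)2/DMPU at −78 °C followed by kinetic protonation with AcOH moves the alkene out of conjugation. The product is the 3-methylidene ester F2.
- KOSiMe3 converts F2 into the potassium carboxylate F3, and (COCl)2 gives the β,γ-unsaturated acid chloride F4.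
- F4 loses HCl by ordinary 1,2-elimination with Et3N already at 25–40 °C under high dilution. The fallback comes back to the route at the vinylketene 12, which cyclises at the lower temperature.

**Step 13 (double angeloylation).**
- The risk is that the neopentyl C7–OH acylates slowly, and forcing conditions can turn angelate into tiglate.
- The fallback sets out from 19. Esterification with 2-[bis(2,2,2-trifluoroethoxy)phosphoryl]propanoic acid (DCC, DMAP, CH2Cl2) involves no alkene that could isomerise. It gives the bis(phosphonopropanoate) F5.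
- A double Still–Gennari olefination then builds both (Z)-2-methylbut-2-enoates directly on the esters. The conditions are KN(SiMe3)2, 18-crown-6, THF, −78 °C, then acetaldehyde. The fallback comes back to the route at 22.

## Further compounds

F1 | step 12 | N-(2-phenylaziridin-1-yl)imine of epoxy ketone 15 (mixture at the aziridine carbon) | CC1(C)O[C@@H]1[C@@H](O)C[C@@]2(C)[C@@H]3[C@@H](O[Si](C)(C)C(C)(C)C)CC(=C)[C@H]2C3=NN4CC4c5ccccc5
F2 | step 9 | methyl (5S,6E,9S)-5-(tert-butyldimethylsilyloxy)-7,11-dimethyl-3-methylidene-9-(triethylsilyloxy)dodeca-6,10-dienoate | COC(=O)CC(=C)C[C@H](O[Si](C)(C)C(C)(C)C)/C=C(\C)C[C@H](O[Si](CC)(CC)CC)C=C(C)C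
F3 | step 9 | potassium salt of the acid of F2 | [K+].[O-]C(=O)CC(=C)C[C@H](O[Si](C)(C)C(C)(C)C)/C=C(\C)C[C@H](O[Si](CC)(CC)CC)C=C(C)C
F4 | step 9 | acid chloride of F3 | ClC(=O)CC(=C)C[C@H](O[Si](C)(C)C(C)(C)C)/C=C(\C)C[C@H](O[Si](CC)(CC)CC)C=C(C)C
F5 | step 13 | 7,8-bis{2-[bis(2,2,2-trifluoroethoxy)phosphoryl]propanoate} of 19 (mixture at the two phosphonate α-carbons) | CC(C(=O)O[C@H]1C[C@@]2(C)[C@@H]3[C@@H](O[Si](C)(C)C(C)(C)C)CC(=C)[C@H]2[C@@H]3C(C)(C)[C@@H]1OC(=O)C(C)P(=O)(OCC(F)(F)F)OCC(F)(F)F)P(=O)(OCC(F)(F)F)OCC(F)(F)F
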